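**Retrosynthetic overview**
1. Feature: the cyclohexene has C1 (quaternary, carrying CH3 and the Z-styryl arm), C2 and C3 (CH2), a C4(CH3)=C5 alkene and C6 (benzylic CH). Coumarin B is bound through its C8 to C6 on the same face as the carbon arm on C1, and its ring oxygen O1 (on C8a) is ortho to that bond. A carboxyl on C1 and O1 therefore fit into a six-membered lactone C6–C1–C(=O)–O1–C8a–C8.
2. Late disconnections: the pyranone of coumarin B (C4–C4a, hydroarylation of an aryl propiolate), the Z-alkene (semi-hydrogenation), the bond from C8 of coumarin A to the alkyne (Sonogashira), and the alkyne carbon (homologation of the lactol made from the lactone).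
3. Key disconnection: the C6–C8 bond of aryl B in the cis-lactone. This leads back to a 3,5-dimethoxyphenyl ester whose tertiary allylic alcohol at C4 delivers the C4–C5–C6 allyl cation.
4. That ester comes from methyl addition to the 4-oxo enone ester. Its acid comes from an enantioselective Diels–Alder reaction of a 1-amino-3-silyloxybutadiene and methacrolein, which fixes C1.
5. Ring order: cyclohexene (Diels–Alder), then the lactone ring (key step, opened again once it has set C6), then the pyranone of coumarin B. Coumarin A is bought as 5,7-dimethoxycoumarin.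

Key step: step 5

Remark: locants C1–C6 in the text are those defined in line 1 of the overview; systematic names carry their own numbering.
Assumption: the (R,R)-diol catalyst is taken to give the (S)-aldehyde in step 1. The sense is to be checked there by reduction to 4-(hydroxymethyl)-4-methylcyclohex-2-enone and comparison of the sign of rotation, and the equally available (S,S)-catalyst is used if the check demands it.
Remark: enantiomeric purity can be raised by recrystallisation of the acid (salt with a chiral amine) or of the lactone from the key step.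

**Step 1**
Reactants: 1 (1E)-3-(tert-butyldimethylsilyloxy)-N,N-dimethylbuta-1,3-dien-1-amine; 2 methacrolein
Product: 4 (1S)-1-methyl-4-oxocyclohex-2-ene-1-carbaldehyde, via Diels–Alder adduct 3 (not isolated)
Conditions: (4R,5R)-2,2-dimethyl-α,α,α′,α′-tetra(1-naphthyl)-1,3-dioxolane-4,5-dimethanol (1-naphthyl-TADDOL, 20 mol %), toluene, −80 °C; then HF, MeCN, 0 °C
Reagents that add atoms: none
Why: Hydrogen-bond-catalysed enantioselective Diels–Alder reaction in which the unsubstituted CH2 terminus of the electron-rich diene bonds to the β-carbon of methacrolein, so that the C(CH3)(CHO) carbon ends up next to C–N, while the diol binds the formyl oxygen, blocks one face of the enal and thereby sets the quaternary centre C1; HF then cleaves the silyl enol ether and the β-amino ketone loses dimethylamine (E1cB), which erases the second centre of 3 and leaves the enone.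

**Step 2**
Reactants: 4 (1S)-1-methyl-4-oxocyclohex-2-ene-1-carbaldehyde
Product: 5 (1S)-1-methyl-4-oxocyclohex-2-ene-1-carboxylic acid
Conditions: NaClO2, NaH2PO4, 2-methyl-2-butene, t-BuOH–H2O, 0 °C to rt
Reagents that add atoms: sodium chlorite, [Na+].[O-]Cl=O
Why: Pinnick oxidation converts the non-enolisable aldehyde into the acid under buffered, mildly acidic conditions that leave the electron-poor enone alone and cannot touch the quaternary centre, while 2-methyl-2-butene takes up the hypochlorous acid.

**Step 3**
Reactants: 5 (1S)-1-methyl-4-oxocyclohex-2-ene-1-carboxylic acid; 6 3,5-dimethoxyphenol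
Product: 7 3,5-dimethoxyphenyl (1S)-1-methyl-4-oxocyclohex-2-ene-1-carboxylate
Conditions: EDC·HCl, DMAP, CH2Cl2, 0 °C to rt
Reagents that add atoms: none
Why: Steglich-type carbodiimide esterification through the acylpyridinium ion, which has no α-hydrogen and hence no ketene or epimerisation pathway, acylates the phenol oxygen and installs the tether before the acid-labile carbinol exists, so that a hydroxy acid prone to bridging lactonisation is never handled.

**Step 4**
Reactants: 7 3,5-dimethoxyphenyl (1S)-1-methyl-4-oxocyclohex-2-ene-1-carboxylate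
Product: 8 3,5-dimethoxyphenyl (1S)-4-hydroxy-1,4-dimethylcyclohex-2-ene-1-carboxylate (both C4 epimers)
Conditions: MeMgBr, CeCl3, THF, −78 °C; aq. NH4Cl at −78 °C
Reagents that add atoms: methylmagnesium bromide, C[Mg]Br
Why: Organocerium-type 1,2-addition (Grignard reagent modified by CeCl3) is far faster at the enone carbonyl than at the α-quaternary aryl ester at −78 °C and suppresses enolisation and conjugate addition; the new carbinol centre C4 forms as a mixture of epimers, which is harmless because step 5 erases it, and the cold quench keeps the alkoxide from attacking the aryl ester.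

**Step 5**
Reactants: 8 3,5-dimethoxyphenyl (1S)-4-hydroxy-1,4-dimethylcyclohex-2-ene-1-carboxylate
Product: 10 (6aS,10aS)-1,3-dimethoxy-6a,9-dimethyl-6a,7,8,10a-tetrahydrobenzo[c]chromen-6-one, via cyclohexenyl cation 9 (not isolated)
Conditions: Sc(OTf)3 (10 mol %), (CF3)2CHOH, 0.005 M, slow addition of 8, 0 °C; Et3N quench
Reagents that add atoms: none
Why: Both C4 epimers of 8 lose hydroxide to Sc(OTf)3 in the strongly ionising, poorly nucleophilic solvent and converge on the single methyl-substituted cyclohexenyl cation 9 (C4–C5–C6), the aryl carbon next to the ester oxygen attacks C6, the arenium ion loses a proton, and the alkene is left between C4 and C5 (dehydrative intramolecular Friedel–Crafts allylation). The closest known reactions are the acid-mediated condensation of p-mentha-2,8-dien-1-ol with resorcinols, where the same kind of cation is arylated at its secondary terminus, and the acid-induced cyclisation of aryl 3-methylbut-2-enoates and cinnamates to 3,4-dihydrocoumarins, where a cation β to an aryl ester carbonyl closes the same lactone ring. The six-membered ring C6–C1–C(=O)–O–C(ipso)–C(ortho) closes 6-exo-trig with respect to the allyl cation, C5 staying outside the new ring, and the C4 terminus is out of reach because bonding there would demand a bridged ring. The new stereocentre C6 is controlled by C1 through the tether: the bond must develop along the p-orbital axis at C6, and the short tether lets the arene reach only the lobe on the side of the C1 carboxyl, hence a cis-fused lactone in which aryl B and the carbon that becomes the styryl arm share one face. The step needs ring closure to beat arylation between two molecules, which high dilution and slow addition favour even though closure runs through the minor ester rotamer, and no choice arises on the arene, because its two carbons next to the ester oxygen are related by symmetry and both profit from one ortho and one para methoxy donor. Any diene formed by proton loss is reprotonated at its terminus and re-enters as 9, and the early amine quench guards against migration of the C4=C5 alkene and against reversal of the arylation.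

**Step 6**
Reactants: 10 (6aS,10aS)-1,3-dimethoxy-6a,9-dimethyl-6a,7,8,10a-tetrahydrobenzo[c]chromen-6-one
Product: 11 (6aS,10aS)-1,3-dimethoxy-6a,9-dimethyl-6a,7,8,10a-tetrahydro-6H-benzo[c]chromen-6-ol (both anomers)
Conditions: i-Bu2AlH (1.1 equiv), CH2Cl2, −78 °C; aq. potassium sodium tartrate
Reagents that add atoms: none
Why: Partial reduction of an aryl lactone by i-Bu2AlH stops at the tetrahedral aluminate at −78 °C, as is usual for 3,4-dihydrocoumarins, and hydrolysis gives the lactol as an inconsequential mixture of anomers with C1 and C6 untouched.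

**Step 7**
Reactants: 11 (6aS,10aS)-1,3-dimethoxy-6a,9-dimethyl-6a,7,8,10a-tetrahydro-6H-benzo[c]chromen-6-ol
Product: 13 2-[(1R,6S)-6-ethynyl-3,6-dimethylcyclohex-2-en-1-yl]-3,5-dimethoxyphenol, via open hydroxy aldehyde 12 (not isolated)
Conditions: dimethyl (1-diazo-2-oxopropyl)phosphonate, K2CO3, MeOH, 0 °C to rt
Reagents that add atoms: dimethyl (1-diazo-2-oxopropyl)phosphonate, CC(=O)C(=[N+]=[N-])P(=O)(OC)OC
Why: Ohira–Bestmann variant of the Seyferth–Gilbert homologation, in which base opens the lactol to the phenoxide aldehyde 12, the diazophosphonate anion made by methanolysis adds to it, and loss of dimethyl phosphate and N2 followed by a 1,2-hydrogen shift gives the terminal alkyne, the aldehyde being non-enolisable so that C1 cannot epimerise.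

**Step 8**
Reactants: 14 5,7-dimethoxycoumarin
Product: 15 8-iodo-5,7-dimethoxychromen-2-one
Conditions: N-iodosuccinimide, CF3CO2H (cat.), MeCN, rt
Reagents that add atoms: N-iodosuccinimide, O=C1CCC(=O)N1I
Why: Electrophilic aromatic iodination by acid-activated N-iodosuccinimide should take C8, which like C6 is ortho or para to both methoxy groups but is flanked by only one of them, whereas C6 sits between both and C3 is much less nucleophilic.

**Step 9**
Reactants: 13 2-[(1R,6S)-6-ethynyl-3,6-dimethylcyclohex-2-en-1-yl]-3,5-dimethoxyphenol; 15 8-iodo-5,7-dimethoxychromen-2-one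
Product: 16 8-{[(1S,2R)-2-(2-hydroxy-4,6-dimethoxyphenyl)-1,4-dimethylcyclohex-3-en-1-yl]ethynyl}-5,7-dimethoxychromen-2-one
Conditions: PdCl2(PPh3)2 (5 mol %), CuI (10 mol %), Et3N–DMF, 50 °C, degassed
Reagents that add atoms: none
Why: Sonogashira coupling, in which oxidative addition of the aryl iodide to zerovalent palladium, transmetalation from the copper acetylide and reductive elimination join C8 of coumarin A to the alkyne, and the fast acetylide pathway under a mild amine base is expected to outrun addition of the free phenol to the triple bond.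

**Step 10**
Reactants: 16 8-{[(1S,2R)-2-(2-hydroxy-4,6-dimethoxyphenyl)-1,4-dimethylcyclohex-3-en-1-yl]ethynyl}-5,7-dimethoxychromen-2-one
Product: 17 8-{(Z)-2-[(1R,2R)-2-(2-hydroxy-4,6-dimethoxyphenyl)-1,4-dimethylcyclohex-3-en-1-yl]ethenyl}-5,7-dimethoxychromen-2-one
Conditions: H2 (1 atm), Pd/CaCO3 poisoned with Pb(OAc)2 (Lindlar catalyst), quinoline, EtOAc, rt
Reagents that add atoms: none
Why: Lindlar semi-hydrogenation delivers both hydrogens to the same face of the adsorbed alkyne and so gives the Z-alkene, while the poisoned surface leaves the trisubstituted ring alkene and the C3=C4 bond of the coumarin alone and releases the hindered alkene before further reduction.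

**Step 11**
Reactants: 17 8-{(Z)-2-[(1R,2R)-2-(2-hydroxy-4,6-dimethoxyphenyl)-1,4-dimethylcyclohex-3-en-1-yl]ethenyl}-5,7-dimethoxychromen-2-one; 18 propiolic acid
Product: 19 2-{(1R,6R)-6-[(Z)-2-(5,7-dimethoxy-2-oxochromen-8-yl)ethenyl]-3,6-dimethylcyclohex-2-en-1-yl}-3,5-dimethoxyphenyl prop-2-ynoate
Conditions: DCC, DMAP (5 mol %), CH2Cl2, −20 to 0 °C
Reagents that add atoms: none
Why: Carbodiimide esterification of the only hydroxyl group by propiolic acid at low temperature is a standard way to aryl propiolates, and little DMAP is used so that conjugate addition to the ynoate is held back.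

**Step 12**
Reactants: 19 2-{(1R,6R)-6-[(Z)-2-(5,7-dimethoxy-2-oxochromen-8-yl)ethenyl]-3,6-dimethylcyclohex-2-en-1-yl}-3,5-dimethoxyphenyl prop-2-ynoate
Product: 20 8-{(1R,6R)-6-[(Z)-2-(5,7-dimethoxy-2-oxochromen-8-yl)ethenyl]-3,6-dimethylcyclohex-2-en-1-yl}-5,7-dimethoxychromen-2-one (target)
Conditions: [(JohnPhos)Au(NCMe)]SbF6 (5 mol %; JohnPhos = (2-biphenylyl)di-tert-butylphosphine), CH2Cl2, rt
Reagents that add atoms: none
Why: Gold-catalysed intramolecular hydroarylation of an aryl propiolate (6-endo-dig), in which the cationic monovalent gold complex activates the ynoate, the only free ring carbon ortho to the ester oxygen, activated by one ortho and one para methoxy group, attacks the terminal alkyne carbon, and rearomatisation followed by protodeauration closes the pyranone of coumarin B under neutral conditions that should not disturb the Z-alkene, the ring alkene or the two stereocentres.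

**Compound list**
1 | (1E)-3-(tert-butyldimethylsilyloxy)-N,N-dimethylbuta-1,3-dien-1-amine | CN(C)/C=C/C(=C)O[Si](C)(C)C(C)(C)C | starting material
2 | methacrolein | CC(=C)C=O | starting material
3 | (1S,2R)-4-(tert-butyldimethylsilyloxy)-2-(dimethylamino)-1-methylcyclohex-3-ene-1-carbaldehyde (endo adduct, NMe2 cis to CHO) | O=C[C@@]1(C)CCC(O[Si](C)(C)C(C)(C)C)=C[C@H]1N(C)C | intermediate
4 | (1S)-1-methyl-4-oxocyclohex-2-ene-1-carbaldehyde | O=C[C@@]1(C)CCC(=O)C=C1 | intermediate
5 | (1S)-1-methyl-4-oxocyclohex-2-ene-1-carboxylic acid | OC(=O)[C@@]1(C)CCC(=O)C=C1 | intermediate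
6 | 3,5-dimethoxyphenol | COc1cc(O)cc(OC)c1 | starting material
7 | 3,5-dimethoxyphenyl (1S)-1-methyl-4-oxocyclohex-2-ene-1-carboxylate | COc1cc(OC)cc(OC(=O)[C@@]2(C)CCC(=O)C=C2)c1 | intermediate
8 | 3,5-dimethoxyphenyl (1S)-4-hydroxy-1,4-dimethylcyclohex-2-ene-1-carboxylate (both C4 epimers) | COc1cc(OC)cc(OC(=O)[C@@]2(C)CCC(C)(O)C=C2)c1 | intermediate
9 | (S)-4-[(3,5-dimethoxyphenoxy)carbonyl]-1,4-dimethylcyclohex-2-en-1-ylium (allyl cation C4–C5–C6) | COc1cc(OC)cc(OC(=O)[C@@]2(C)CC[C+](C)C=C2)c1 | intermediate
10 | (6aS,10aS)-1,3-dimethoxy-6a,9-dimethyl-6a,7,8,10a-tetrahydrobenzo[c]chromen-6-one | COc1cc(OC)c2c(c1)OC(=O)[C@@]1(C)CCC(C)=C[C@@H]21 | intermediate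
11 | (6aS,10aS)-1,3-dimethoxy-6a,9-dimethyl-6a,7,8,10a-tetrahydro-6H-benzo[c]chromen-6-ol (both anomers) | COc1cc(OC)c2c(c1)OC(O)[C@@]1(C)CCC(C)=C[C@@H]21 | intermediate
12 | (1S,2S)-2-(2-hydroxy-4,6-dimethoxyphenyl)-1,4-dimethylcyclohex-3-ene-1-carbaldehyde | O=C[C@@]1(C)CCC(C)=C[C@H]1c1c(O)cc(OC)cc1OC | intermediate
13 | 2-[(1R,6S)-6-ethynyl-3,6-dimethylcyclohex-2-en-1-yl]-3,5-dimethoxyphenol | C#C[C@@]1(C)CCC(C)=C[C@H]1c1c(O)cc(OC)cc1OC | intermediate
14 | 5,7-dimethoxycoumarin | COc1cc(OC)c2ccc(=O)oc2c1 | starting material
15 | 8-iodo-5,7-dimethoxychromen-2-one | COc1cc(OC)c2ccc(=O)oc2c1I | intermediate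
16 | 8-{[(1S,2R)-2-(2-hydroxy-4,6-dimethoxyphenyl)-1,4-dimethylcyclohex-3-en-1-yl]ethynyl}-5,7-dimethoxychromen-2-one | COc1cc(OC)c2ccc(=O)oc2c1C#C[C@@]1(C)CCC(C)=C[C@H]1c1c(O)cc(OC)cc1OC | intermediate
17 | 8-{(Z)-2-[(1R,2R)-2-(2-hydroxy-4,6-dimethoxyphenyl)-1,4-dimethylcyclohex-3-en-1-yl]ethenyl}-5,7-dimethoxychromen-2-one | COc1cc(OC)c2ccc(=O)oc2c1/C=C\[C@@]1(C)CCC(C)=C[C@H]1c1c(O)cc(OC)cc1OC | intermediate
18 | propiolic acid | C#CC(=O)O | starting material
19 | 2-{(1R,6R)-6-[(Z)-2-(5,7-dimethoxy-2-oxochromen-8-yl)ethenyl]-3,6-dimethylcyclohex-2-en-1-yl}-3,5-dimethoxyphenyl prop-2-ynoate | COc1cc(OC)c2ccc(=O)oc2c1/C=C\[C@@]1(C)CCC(C)=C[C@H]1c1c(OC(=O)C#C)cc(OC)cc1OC | intermediate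
20 | 8-{(1R,6R)-6-[(Z)-2-(5,7-dimethoxy-2-oxochromen-8-yl)ethenyl]-3,6-dimethylcyclohex-2-en-1-yl}-5,7-dimethoxychromen-2-one | COc1cc(OC)c2ccc(=O)oc2c1/C=C\[C@@]1(C)CCC(C)=C[C@H]1c1c(OC)cc(OC)c2ccc(=O)oc12 | target

**Total step count:** 12. **Longest linear sequence:** 11 steps (steps 1–7 and 9–12; step 8 is the side branch).

**Steps most likely to fail**

**Step 5.**
- What may go wrong: closure has to pass through the minor ester rotamer. It may therefore be overtaken by arylation between molecules, by proton loss to dienes that do not return, by capture of the cation by the ester carbonyl followed by hydrolytic loss of the phenol, or by acid-driven migration of the ring alkene.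
- Fallback (sets out from 5 and 6, comes back at 10): acid 5 is treated with excess MeMgBr and CeCl3 in THF at −78 °C to give (1S)-4-hydroxy-1,4-dimethylcyclohex-2-ene-1-carboxylic acid F1.
- F1 and phenol 6 are then condensed without a tether by BF3·OEt2 in CH2Cl2 over MgSO4, in the manner of the terpenylation of resorcinols.
- Arylation of such a cation by so electron-rich a ring is reversible under acid. Only the ortho adduct with aryl and carboxyl on one face can lactonise, namely (1S,2S)-2-(2-hydroxy-4,6-dimethoxyphenyl)-1,4-dimethylcyclohex-3-ene-1-carboxylic acid F2. Lactonisation should therefore drain the equilibrating mixture into 10.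

**Step 12.**
- What may go wrong: the gold cation may be held by the alkenes or by the lactone carbonyls, so that turnover stalls. Traces of acid may isomerise the strained Z-alkene or cleave the hindered aryl propiolate.
- Fallback (sets out from 17, comes back at 20, steps 11 and 12 bypassed): ortho-selective Casnati–Skattebøl formylation of 17 (MgCl2, Et3N, paraformaldehyde, MeCN, reflux) should give 8-{(Z)-2-[(1R,2R)-2-(3-formyl-2-hydroxy-4,6-dimethoxyphenyl)-1,4-dimethylcyclohex-3-en-1-yl]ethenyl}-5,7-dimethoxychromen-2-one F5.
- Heating F5 with (triphenylphosphoranylidene)ketene in toluene adds the phenol to the cumulated ylide and gives the aryl (triphenylphosphoranylidene)acetate F6.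
- F6 closes the pyranone by an intramolecular Wittig reaction and delivers 20 without any π-acid.

**Step 9.**
- What may go wrong: oxidative addition to the electron-rich, doubly ortho-substituted iodide and coupling to an alkyne on a quaternary carbon may be slow. Oxidative homocoupling of the alkyne or addition of the neighbouring phenol O–H across the triple bond may then take over.
- Fallback (sets out from 11 and 15, comes back at 17, steps 7, 9 and 10 bypassed): Stork–Zhao olefination of lactol 11 (the ylide from (iodomethyl)triphenylphosphonium iodide and excess NaHMDS, THF, −78 °C) should give 2-{(1R,6S)-6-[(Z)-2-iodoethenyl]-3,6-dimethylcyclohex-2-en-1-yl}-3,5-dimethoxyphenol F3.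
- Miyaura borylation of 15 (B2pin2, PdCl2(dppf), KOAc, dioxane, 80 °C) gives 5,7-dimethoxy-8-(4,4,5,5-tetramethyl-1,3,2-dioxaborolan-2-yl)chromen-2-one F4.
- Suzuki–Miyaura coupling of F3 and F4 (Pd(OAc)2, SPhos, K3PO4, THF–H2O) proceeds with retention of the alkene geometry and leads straight to 17.

**Further compounds**
F1 | step 5 | (1S)-4-hydroxy-1,4-dimethylcyclohex-2-ene-1-carboxylic acid (both C4 epimers) | OC(=O)[C@@]1(C)CCC(C)(O)C=C1
F2 | step 5 | (1S,2S)-2-(2-hydroxy-4,6-dimethoxyphenyl)-1,4-dimethylcyclohex-3-ene-1-carboxylic acid | OC(=O)[C@@]1(C)CCC(C)=C[C@H]1c1c(O)cc(OC)cc1OC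
F3 | step 9 | 2-{(1R,6S)-6-[(Z)-2-iodoethenyl]-3,6-dimethylcyclohex-2-en-1-yl}-3,5-dimethoxyphenol | I/C=C\[C@@]1(C)CCC(C)=C[C@H]1c1c(O)cc(OC)cc1OC
F4 | step 9 | 5,7-dimethoxy-8-(4,4,5,5-tetramethyl-1,3,2-dioxaborolan-2-yl)chromen-2-one | COc1cc(OC)c2ccc(=O)oc2c1B1OC(C)(C)C(C)(C)O1
F5 | step 12 | 8-{(Z)-2-[(1R,2R)-2-(3-formyl-2-hydroxy-4,6-dimethoxyphenyl)-1,4-dimethylcyclohex-3-en-1-yl]ethenyl}-5,7-dimethoxychromen-2-one | COc1cc(OC)c2ccc(=O)oc2c1/C=C\[C@@]1(C)CCC(C)=C[C@H]1c1c(O)c(C=O)c(OC)cc1OC
F6 | step 12 | 2-{(1R,6R)-6-[(Z)-2-(5,7-dimethoxy-2-oxochromen-8-yl)ethenyl]-3,6-dimethylcyclohex-2-en-1-yl}-6-formyl-3,5-dimethoxyphenyl (triphenylphosphoranylidene)acetate | COc1cc(OC)c2ccc(=O)oc2c1/C=C\[C@@]1(C)CCC(C)=C[C@H]1c1c(OC(=O)C=P(c2ccccc2)(c2ccccc2)c2ccccc2)c(C=O)c(OC)cc1OC
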